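**Retrosynthetic overview**

1. Feature: ring A (the phenol ring) has four contiguous C–Br carbons, C3–C6, flanked by the two oxygen-bearing carbons C1 (OH) and C2 (O–aryl). C3–C6 with their bromines map onto the four carbons of tetrabromothiophene, and C1–C2 onto an alkyne carrying boron (latent OH) and phenoxy.
2. Last disconnections: C2'–Br and C4'–Br of ring B (electrophilic bromination of phenyl ether 16), then C1–O (oxidation of the C1–B bond of 14).
3. Key disconnection: C1–C6 and C2–C3 of ring A, by (4+2) cycloaddition of tetrabromothiophene 1,1-dioxide 3 with the phenoxyethynyl boronate 12 and loss of SO2.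
4. 3 comes from tetrabromothiophene 1 by S-oxidation; 12 comes from phenol 4, trichloroethylene 5 and the isopropoxy dioxaborolane 8 through the dichlorovinyl ether 7.
5. Ring order: ring B is bought as phenol; ring A is the only ring formed (step 4).

Key step: step 4

Remark: the target is achiral, so no stereocentre has to be set. Ring A is numbered C1 (OH), C2 (O–aryl), C3–C6 (Br); ring B is numbered C1' (O), C2' and C4' (Br).

**Route**

Step 1
Reactants: 1 tetrabromothiophene
Product: 3 2,3,4,5-tetrabromothiophene 1,1-dioxide, via tetrabromothiophene 1-oxide 2 (not isolated)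
Conditions: urea·H2O2, (CF3CO)2O, CH2Cl2, 0 °C → rt
Reagents that add atoms: trifluoroperacetic acid, OOC(=O)C(F)(F)F, made in the flask from urea–hydrogen peroxide, NC(N)=O.OO, and trifluoroacetic anhydride, O=C(OC(=O)C(F)(F)F)C(F)(F)F
Why: Peracid S-oxidation (sulfide to sulfoxide to sulfone) with anhydrous CF3CO3H, which is strong enough for the poorly nucleophilic sulfur of a tetrahalothiophene; the four bromines also block the self-dimerisation that destroys less substituted thiophene dioxides, so 3 should be an isolable solid.

Step 2
Reactants: 4 phenol; 5 trichloroethylene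
Product: 7 (E)-1,2-dichlorovinyl phenyl ether, via dichloroacetylene 6 (not isolated)
Conditions: K2CO3, DMF, 70 °C
Reagents that add atoms: none
Why: Base-induced dehydrochlorination of trichloroethylene gives dichloroacetylene, to which phenoxide adds in an anti sense (nucleophilic addition to a haloalkyne, the Greene-type dichlorovinyl ether synthesis), so the E ether with trans chlorines should form.

Step 3
Reactants: 7 (E)-1,2-dichlorovinyl phenyl ether; 8 2-isopropoxy-4,4,5,5-tetramethyl-1,3,2-dioxaborolane
Product: 12 4,4,5,5-tetramethyl-2-(phenoxyethynyl)-1,3,2-dioxaborolane, via chloro(phenoxy)acetylene 9 (not isolated), via lithium phenoxyacetylide 10 (not isolated), via lithium isopropoxy(alkynyl)borate 11 (not isolated)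
Conditions: n-BuLi (2.05 equiv), THF, −78 → −40 °C; 8, −78 °C; HCl·Et2O (1.0 equiv), −78 °C → rt; filter under Ar, use crude
Reagents that add atoms: none
Why: Vinylic deprotonation with loss of LiCl gives chloroalkyne 9, Li–Cl exchange with the second equivalent of n-BuLi gives acetylide 10, and its addition to boron followed by protonation of the isopropoxide of ate complex 11 with one equivalent of dry HCl releases 12 (Greene-type ynol ether synthesis joined to the Brown alkynylboronate synthesis); the alkoxide is the strongest base present and should be protonated before the ynol ether, and the phenoxy group has no β-hydrogen for retro-ene loss of ketene.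

Step 4
Reactants: 3 2,3,4,5-tetrabromothiophene 1,1-dioxide; 12 4,4,5,5-tetramethyl-2-(phenoxyethynyl)-1,3,2-dioxaborolane
Product: 14 4,4,5,5-tetramethyl-2-(2,3,4,5-tetrabromo-6-phenoxyphenyl)-1,3,2-dioxaborolane, via bridged sulfone cycloadduct 13 (not isolated)
Conditions: PhMe, 80 °C, Ar (12 in slight excess)
Reagents that add atoms: none
Why: Proposed new method: the sulfone 3 is an electron-poor diene held s-cis in a five-membered ring and the phenoxy group makes the alkyne of 12 electron-rich, so an inverse-electron-demand (4+2) cycloaddition should join the two sulfone α-carbons to the two alkyne carbons (bonds C1–C6 and C2–C3) to give the 7-thiabicyclo[2.2.1]heptadiene 7,7-dioxide 13, which should lose SO2 by cheletropic extrusion at the reaction temperature. The closest known reactions are the Diels–Alder/SO2-extrusion of tetrahalothiophene 1,1-dioxides with alkynes and the cycloadditions of alkynylboronates with electron-poor dienes such as cyclopentadienones, 2-pyrones and tetrazines, which give arylboronates; not yet shown is a thiophene dioxide reacting with an alkynylboronate that is also an ynol ether. Ring A is closed by this concerted, probably asynchronous, suprafacial cycloaddition and is aromatic as soon as SO2 has left. The two bridgehead stereocentres of 13 are linked by the bicycle and vanish on extrusion, so no stereocentre has to be controlled. No regiochemistry arises because the diene is symmetrical; the selectivity needed is (4+2) addition in preference to stepwise zwitterionic addition or oligomerisation of the ynol ether, together with retention of the C–B bond. The low LUMO of 3 should make the cycloaddition fast, the π-acceptor boron on the nucleophilic alkyne carbon tempers the polarisation of the ynol ether, the phenoxy group cannot fragment to a ketene, and dry aprotic toluene leaves no proton source for protodeboronation.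

Step 5
Reactants: 14 4,4,5,5-tetramethyl-2-(2,3,4,5-tetrabromo-6-phenoxyphenyl)-1,3,2-dioxaborolane
Product: 16 3,4,5,6-tetrabromo-2-phenoxyphenol, via aryl pinacol borate 15 (not isolated)
Conditions: NaBO3·4H2O, THF/H2O, rt; then 1 M HCl
Reagents that add atoms: sodium perborate (used as NaBO3·4H2O, the dimeric peroxoborate salt), [Na+].[Na+].O[B-]1(O)OO[B-](O)(O)OO1
Why: ipso-Oxidation of the arylboronate by 1,2-shift of the aryl group from boron to oxygen in the peroxoborate (boronate oxidation); perborate is only mildly basic, so oxidation should outrun base-induced protodeboronation of this electron-poor, doubly ortho-substituted boronate, and the aryl bromides and the diaryl ether are inert.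

Step 6
Reactants: 16 3,4,5,6-tetrabromo-2-phenoxyphenol
Product: 18 3,4,5,6-tetrabromo-2-(2,4-dibromophenoxy)phenol, via 3,4,5,6-tetrabromo-2-(4-bromophenoxy)phenol 17 (not isolated)
Conditions: Br2 (2.2 equiv), AcOH, rt → 60 °C; aq NaHSO3
Reagents that add atoms: bromine, BrBr
Why: Electrophilic aromatic bromination; ring A has no free position, so only ring B reacts, the ether oxygen directing first to the less hindered para carbon C4' and then to the ortho carbon C2', while C6' should be slower on the twice-deactivated ring; the acidic medium without added base disfavours ipso-bromination of the phenol, and the bisulfite quench returns any bromodienone to the phenol.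

**Compound list**

1 | tetrabromothiophene | Brc1sc(Br)c(Br)c1Br | starting material
2 | 2,3,4,5-tetrabromothiophene 1-oxide | O=S1C(Br)=C(Br)C(Br)=C1Br | intermediate
3 | 2,3,4,5-tetrabromothiophene 1,1-dioxide | O=S1(=O)C(Br)=C(Br)C(Br)=C1Br | intermediate
4 | phenol | Oc1ccccc1 | starting material
5 | trichloroethylene | ClC=C(Cl)Cl | starting material
6 | dichloroacetylene | ClC#CCl | intermediate
7 | (E)-1,2-dichlorovinyl phenyl ether (chlorines trans) | Cl/C=C(/Cl)Oc1ccccc1 | intermediate
8 | 2-isopropoxy-4,4,5,5-tetramethyl-1,3,2-dioxaborolane | CC(C)OB1OC(C)(C)C(C)(C)O1 | starting material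
9 | chloro(phenoxy)acetylene | ClC#COc1ccccc1 | intermediate
10 | lithium phenoxyacetylide | [Li]C#COc1ccccc1 | intermediate
11 | lithium isopropoxy(phenoxyethynyl)(pinacolato)borate | [Li+].CC(C)O[B-]1(C#COc2ccccc2)OC(C)(C)C(C)(C)O1 | intermediate
12 | 4,4,5,5-tetramethyl-2-(phenoxyethynyl)-1,3,2-dioxaborolane | CC1(C)OB(C#COc2ccccc2)OC1(C)C | intermediate
13 | 1,4,5,6-tetrabromo-2-phenoxy-3-(4,4,5,5-tetramethyl-1,3,2-dioxaborolan-2-yl)-7-thiabicyclo[2.2.1]hepta-2,5-diene 7,7-dioxide (racemic, one enantiomer drawn) | O=S1(=O)[C@]2(Br)C(Br)=C(Br)[C@@]1(Br)C(Oc3ccccc3)=C2B4OC(C)(C)C(C)(C)O4 | intermediate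
14 | 4,4,5,5-tetramethyl-2-(2,3,4,5-tetrabromo-6-phenoxyphenyl)-1,3,2-dioxaborolane | CC1(C)OB(OC1(C)C)c1c(Br)c(Br)c(Br)c(Br)c1Oc1ccccc1 | intermediate
15 | 4,4,5,5-tetramethyl-2-(2,3,4,5-tetrabromo-6-phenoxyphenoxy)-1,3,2-dioxaborolane | CC1(C)OB(Oc2c(Br)c(Br)c(Br)c(Br)c2Oc3ccccc3)OC1(C)C | intermediate
16 | 3,4,5,6-tetrabromo-2-phenoxyphenol | Oc1c(Br)c(Br)c(Br)c(Br)c1Oc1ccccc1 | intermediate
17 | 3,4,5,6-tetrabromo-2-(4-bromophenoxy)phenol | Oc1c(Br)c(Br)c(Br)c(Br)c1Oc1ccc(Br)cc1 | intermediate
18 | 3,4,5,6-tetrabromo-2-(2,4-dibromophenoxy)phenol | Oc1c(Br)c(Br)c(Br)c(Br)c1Oc1ccc(Br)cc1Br | target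

**Step count**

Total steps: 6. Longest linear sequence: 5 steps (phenol 4 → 7 → 12 → 14 → 16 → 18, steps 2 to 6); step 1 is the second branch.

**Steps most likely to fail**

1. Step 4 (proposed new method). The ynol ether boronate may be consumed by stepwise zwitterionic addition or oligomerisation, or lose boron by protodeboronation, faster than it cycloadds, and the bulky boronate may slow the approach to the fully substituted diene. Fallback with known chemistry, setting out from 10 and 3 and coming back at 14:
   - Lithium phenoxyacetylide 10, generated from 7 as in step 3, is quenched with methanol at −78 °C to give phenoxyacetylene F1, which is used fresh.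
   - F1 and 3 in toluene at 60–80 °C should give 1,2,3,4-tetrabromo-5-phenoxybenzene F3 through the bridged sulfone F2 with loss of SO2. This is the established alkyne Diels–Alder/SO2-extrusion of tetrahalothiophene dioxides, with a smaller dienophile.
   - The single ring A hydrogen of F3, flanked by Br and O–aryl, is removed with TMPMgCl·LiCl in THF at −40 °C (directed magnesiation) to give the arylmagnesium chloride F4.
   - F4 is trapped at low temperature with 8 to give 14.

2. Step 3. The ynol ether carbon may be protonated during acid collapse of the ate complex, with loss of boron, or the alkynylboronate may hydrolyse during isolation. Fallback setting out from 10 and 3 and coming back at 14: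
   - 10 is trapped with triisopropyl borate to give lithium triisopropoxy(phenoxyethynyl)borate F5, a tetracoordinate salt that is isolated by evaporation and keeps the C–B bond masked.
   - F5 is suspended in toluene and treated with Me3SiCl at 0 °C. Its three alkoxides are equivalent, so this non-protic unmasking can only release diisopropyl (phenoxyethynyl)boronate F6.
   - 3 is added to the same flask without isolation of F6 and the mixture is warmed to 80 °C. Cycloaddition through the bridged sulfone F7 and loss of SO2 should give diisopropyl (2,3,4,5-tetrabromo-6-phenoxyphenyl)boronate F8.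
   - Exchange with pinacol gives 14.

3. Step 6. Bromination may stop at the monobromide, run on to C6', or attack ring A ipso at the free phenol. Fallback setting out from 16 and coming back at 18:
   - 16 is acetylated (Ac2O, pyridine, DMAP) to 2,3,4,5-tetrabromo-6-phenoxyphenyl acetate F9.
   - With the phenol masked, Br2 with catalytic FeBr3 in CH2Cl2 can be used and dosed in two stages. This should take F9 through 2,3,4,5-tetrabromo-6-(4-bromophenoxy)phenyl acetate F10, which can be isolated and checked, to 2,3,4,5-tetrabromo-6-(2,4-dibromophenoxy)phenyl acetate F11.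
   - K2CO3 in MeOH then frees 18.

**Further compounds**

F1 | step 4 | phenoxyacetylene | C#COc1ccccc1
F2 | step 4 | 1,4,5,6-tetrabromo-2-phenoxy-7-thiabicyclo[2.2.1]hepta-2,5-diene 7,7-dioxide (racemic, not isolated) | O=S1(=O)[C@]2(Br)C(Br)=C(Br)[C@@]1(Br)C(Oc3ccccc3)=C2
F3 | step 4 | 1,2,3,4-tetrabromo-5-phenoxybenzene | Brc1cc(Oc2ccccc2)c(Br)c(Br)c1Br
F4 | step 4 | (2,3,4,5-tetrabromo-6-phenoxyphenyl)magnesium chloride | Cl[Mg]c1c(Br)c(Br)c(Br)c(Br)c1Oc1ccccc1
F5 | step 3 | lithium triisopropoxy(phenoxyethynyl)borate | [Li+].CC(C)O[B-](OC(C)C)(OC(C)C)C#COc1ccccc1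
F6 | step 3 | diisopropyl (phenoxyethynyl)boronate | CC(C)OB(OC(C)C)C#COc1ccccc1
F7 | step 3 | diisopropyl (1,4,5,6-tetrabromo-3-phenoxy-7,7-dioxo-7-thiabicyclo[2.2.1]hepta-2,5-dien-2-yl)boronate (racemic, not isolated) | O=S1(=O)[C@]2(Br)C(Br)=C(Br)[C@@]1(Br)C(Oc3ccccc3)=C2B(OC(C)C)OC(C)C
F8 | step 3 | diisopropyl (2,3,4,5-tetrabromo-6-phenoxyphenyl)boronate | CC(C)OB(OC(C)C)c1c(Br)c(Br)c(Br)c(Br)c1Oc1ccccc1
F9 | step 6 | 2,3,4,5-tetrabromo-6-phenoxyphenyl acetate | CC(=O)Oc1c(Br)c(Br)c(Br)c(Br)c1Oc1ccccc1
F10 | step 6 | 2,3,4,5-tetrabromo-6-(4-bromophenoxy)phenyl acetate | CC(=O)Oc1c(Br)c(Br)c(Br)c(Br)c1Oc1ccc(Br)cc1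
F11 | step 6 | 2,3,4,5-tetrabromo-6-(2,4-dibromophenoxy)phenyl acetate | CC(=O)Oc1c(Br)c(Br)c(Br)c(Br)c1Oc1ccc(Br)cc1Br
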